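**Plan**

1. Cuts: the ArCH2–C6 bond of ring A (the cyclohexadienone ring), then the butanoyl–C2 bond, then two ring-A bonds at once, C1–C6 and C3–C4; in ring B (the arene) the C–CH2 and C–butanoyl bonds.
2. Enabling feature: ring A is a cyclohexane-1,3,5-trione (drawn as a dienol) whose oxygen-bearing C1, C3, C5 alternate with C2, C4, C6. C4(CH3)2–C5(O)–C6 is a ketone with its two α-carbons and C1(O)–C2–C3(O) a malonyl unit, so a double C-acylation is polarity-matched and quaternary C4 rules out aromatisation.
3. Forward: ring A is made first, in one operation, from 3-methylbutan-2-one (as its tetrasubstituted silyl enol ether) and malonyl dichloride (filicinic acid), then C-butanoylated.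
4. Ring B is bought as 5-methoxyresorcinol; two directed lithiations place CH2NMe2 between the two protected hydroxyls and the butanoyl group between OMOM and OMe.
5. The halves are joined last: the Mannich base gives an ortho-quinone methide that is trapped by the one free ring carbon of butyrylfilicinic acid.
6. Stereochemistry: the target has no stereocentre; only regiochemistry matters, and symmetry (5, 8) plus directed metalation fix it.

Key step: step 2

Assumption: the target is the drawn enol tautomer of an achiral, freely tautomerising triketone; ring-A locants follow the target name (C1 carbonyl, C2 butanoyl, C4 gem-dimethyl, C6 benzyl).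

**Route**

Step 1
Reactants: 1 3-methylbutan-2-one
Product: 2 trimethyl[(3-methylbut-2-en-2-yl)oxy]silane
Conditions: TMSCl, Et3N, DMF, reflux; pentane work-up, distillation
Reagents that add atoms: chlorotrimethylsilane, C[Si](C)(C)Cl
Why: Silyl enol ether formation under equilibrating (House) conditions should favour the more substituted, tetrasubstituted enol ether, which puts the nucleophilic carbon on the isopropyl carbon that must become quaternary C4.

Step 2
Reactants: 2 trimethyl[(3-methylbut-2-en-2-yl)oxy]silane; 3 malonyl dichloride
Product: 5 filicinic acid (3,5-dihydroxy-4,4-dimethylcyclohexa-2,5-dien-1-one), via 4,4-dimethyl-3,5-dioxohexanoyl chloride 4 (not isolated)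
Conditions: Et2O, −20 °C → 20 °C, equimolar, 2 added slowly to 3
Reagents that add atoms: none
Why: The tetrasubstituted enol ether is C-acylated by one acid chloride group of 3 with loss of TMSCl to give 4, whose methyl ketone then enolises (HCl autocatalysis) and attacks the second acid chloride, or the acylketene derived from it, through carbon to close the trione, which tautomerises to dienol 5. The closest known reaction type is the Effenberger cyclisation, the α,α′-annulation of ketone enol ethers with malonyl dichloride to cyclic 1,3,5-triones, best known for bicyclo[3.3.1]nonane-2,4,9-triones from cyclohexanone enol ethers. The ring closes in a 6-(enolendo)-exo-trig mode at the acyl carbon. No stereocentre arises, since C4 carries two identical methyl groups and all other ring carbons are trigonal. The step needs C- instead of O-acylation in the closure and one site for each acylation; the first acylation at the fully substituted carbon leaves a quaternary centre, so the usual escape to a 4-hydroxy-2-pyranone (O-closure of an enol conjugated with the new acyl group) is shut, the ketone can enolise only toward its methyl group, and the two ring CH positions of 5 are equivalent by symmetry. Equimolar amounts, low temperature and the low solubility of 5 in ether should limit further acylation of the enolic product.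

Step 3
Reactants: 5 filicinic acid
Product: 6 butyrylfilicinic acid (2-butanoyl-3,5-dihydroxy-4,4-dimethylcyclohexa-2,5-dien-1-one)
Conditions: butanoyl chloride, AlCl3, PhNO2, 20 → 50 °C; then ice/aq HCl
Reagents that add atoms: butanoyl chloride, CCCC(=O)Cl
Why: Friedel–Crafts C-acylation of the vinylogous acid (the standard entry to acylfilicinic acids) should occur at one of the two symmetry-equivalent enolic ring carbons, and the first acyl group deactivates the ring toward a second acylation.

Step 4
Reactants: 7 5-methoxybenzene-1,3-diol
Product: 8 1-methoxy-3,5-bis(methoxymethoxy)benzene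
Conditions: MOMCl, iPr2NEt, CH2Cl2, 0 → 20 °C
Reagents that add atoms: chloromethyl methyl ether, COCCl
Why: O-Alkylation of both phenols (MOM protection) removes the acidic protons and turns the two oxygens into strong directing groups for metalation.

Step 5
Reactants: 8 1-methoxy-3,5-bis(methoxymethoxy)benzene
Product: 10 1-[4-methoxy-2,6-bis(methoxymethoxy)phenyl]-N,N-dimethylmethanamine, via aryllithium 9 (not isolated)
Conditions: n-BuLi, THF, 0 °C; then Me2N=CH2 iodide (Eschenmoser's salt), −78 → 20 °C
Reagents that add atoms: dimethylmethylideneammonium iodide, C=[N+](C)C.[I-]; n-butyllithium, [Li]CCCC (supplies the lithium of 9 only)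
Why: Directed ortho-metalation should take place at the ring carbon flanked by both OMOM groups (cooperative chelation), and the aryllithium is aminomethylated by the preformed iminium salt in a Mannich-type addition.

Step 6
Reactants: 10 1-[4-methoxy-2,6-bis(methoxymethoxy)phenyl]-N,N-dimethylmethanamine
Product: 13 1-{3-[(dimethylamino)methyl]-6-methoxy-2,4-bis(methoxymethoxy)phenyl}butan-1-one, via aryllithium 11 (not isolated), via tetrahedral lithium adduct 12 (not isolated)
Conditions: n-BuLi, THF, 0 °C; then N-methoxy-N-methylbutanamide, −78 → 0 °C; then H2O
Reagents that add atoms: N-methoxy-N-methylbutanamide, CCCC(=O)N(C)OC; n-butyllithium, [Li]CCCC (supplies the lithium of 11 and 12 only)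
Why: A second directed ortho-metalation can only occur at one of the two equivalent remaining ring positions (each between OMOM and OMe), and the Weinreb ketone synthesis stops at the ketone because the chelated tetrahedral adduct survives until work-up.

Step 7
Reactants: 13 1-{3-[(dimethylamino)methyl]-6-methoxy-2,4-bis(methoxymethoxy)phenyl}butan-1-one
Product: 14 1-{3-[(dimethylamino)methyl]-2,4-dihydroxy-6-methoxyphenyl}butan-1-one hydrochloride
Conditions: HCl in MeOH (1.25 M), 20 → 40 °C; evaporation
Reagents that add atoms: hydrogen chloride, Cl
Why: Acid-catalysed acetal exchange with methanol (MOM cleavage) frees both phenols while the amine is held as its hydrochloride, so the Mannich base should not eliminate prematurely.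

Step 8
Reactants: 14 1-{3-[(dimethylamino)methyl]-2,4-dihydroxy-6-methoxyphenyl}butan-1-one hydrochloride; 6 butyrylfilicinic acid
Product: 16 2-butanoyl-6-[(3-butanoyl-2,6-dihydroxy-4-methoxyphenyl)methyl]-3,5-dihydroxy-4,4-dimethylcyclohexa-2,5-dien-1-one, via ortho-quinone methide 15 (not isolated)
Conditions: Et3N (1 equiv), 1,4-dioxane, 80 °C, N2
Reagents that add atoms: none
Why: Thermal deamination of the phenolic Mannich base (retro-Mannich elimination) should give ortho-quinone methide 15, which is trapped in a Michael addition by the only nucleophilic ring carbon of vinylogous acid 6, the step being driven by rearomatisation of ring B and the site of the bridge on both rings being fixed by the precursors.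

**Compound list**

1 | 3-methylbutan-2-one | CC(=O)C(C)C | starting material
2 | trimethyl[(3-methylbut-2-en-2-yl)oxy]silane | CC(O[Si](C)(C)C)=C(C)C | intermediate
3 | malonyl dichloride (propanedioyl dichloride) | O=C(Cl)CC(=O)Cl | starting material
4 | 4,4-dimethyl-3,5-dioxohexanoyl chloride | CC(=O)C(C)(C)C(=O)CC(=O)Cl | intermediate
5 | filicinic acid (3,5-dihydroxy-4,4-dimethylcyclohexa-2,5-dien-1-one) | CC1(C)C(O)=CC(=O)C=C1O | intermediate
6 | butyrylfilicinic acid (2-butanoyl-3,5-dihydroxy-4,4-dimethylcyclohexa-2,5-dien-1-one) | CCCC(=O)C1=C(O)C(C)(C)C(O)=CC1=O | intermediate
7 | 5-methoxybenzene-1,3-diol (5-methoxyresorcinol) | COc1cc(O)cc(O)c1 | starting material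
8 | 1-methoxy-3,5-bis(methoxymethoxy)benzene | COCOc1cc(OC)cc(OCOC)c1 | intermediate
9 | [4-methoxy-2,6-bis(methoxymethoxy)phenyl]lithium | [Li]c1c(OCOC)cc(OC)cc1OCOC | intermediate
10 | 1-[4-methoxy-2,6-bis(methoxymethoxy)phenyl]-N,N-dimethylmethanamine | CN(C)Cc1c(OCOC)cc(OC)cc1OCOC | intermediate
11 | {3-[(dimethylamino)methyl]-6-methoxy-2,4-bis(methoxymethoxy)phenyl}lithium | CN(C)Cc1c(OCOC)c([Li])c(OC)cc1OCOC | intermediate
12 | lithium 1-{3-[(dimethylamino)methyl]-6-methoxy-2,4-bis(methoxymethoxy)phenyl}-1-[methoxy(methyl)amino]butan-1-olate | CCCC(O[Li])(N(C)OC)c1c(OC)cc(OCOC)c(CN(C)C)c1OCOC | intermediate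
13 | 1-{3-[(dimethylamino)methyl]-6-methoxy-2,4-bis(methoxymethoxy)phenyl}butan-1-one | CCCC(=O)c1c(OC)cc(OCOC)c(CN(C)C)c1OCOC | intermediate
14 | 1-{3-[(dimethylamino)methyl]-2,4-dihydroxy-6-methoxyphenyl}butan-1-one hydrochloride | CCCC(=O)c1c(OC)cc(O)c(C[NH+](C)C)c1O.[Cl-] | intermediate
15 | 4-butanoyl-5-hydroxy-3-methoxy-6-methylidenecyclohexa-2,4-dien-1-one | C=C1C(=O)C=C(OC)C(C(=O)CCC)=C1O | intermediate
16 | 2-butanoyl-6-[(3-butanoyl-2,6-dihydroxy-4-methoxyphenyl)methyl]-3,5-dihydroxy-4,4-dimethylcyclohexa-2,5-dien-1-one (desaspidin BB) | CCCC(=O)C1=C(O)C(C)(C)C(O)=C(Cc2c(O)cc(OC)c(C(=O)CCC)c2O)C1=O | target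

**Count and risks**

Total step count: 8. Longest linear sequence: 5 steps (7 → 8 → 10 → 13 → 14 → 16, steps 4 to 8); the ring-A branch (steps 1 to 3) joins at step 8.

Step 2. What may go wrong: closure through the enol oxygen instead of carbon, further acylation of the enolic product by the diacid chloride, and intermolecular acylation leading to oligomers. Fallback: the annulation is divided into two known operations with a malonyl unit whose two ends differ. Setting out from 2, a ZnCl2-mediated C-acylation with methyl 3-chloro-3-oxopropanoate (CH2Cl2/Et2O, 0 → 20 °C) should give methyl 4,4-dimethyl-3,5-dioxohexanoate F1. An intramolecular Claisen (Dieckmann-type) condensation of F1 (NaOMe, MeOH, reflux; then aq HCl) then closes the methyl ketone carbon onto the ester. Under these equilibrating conditions any O-acylation is reversible and the trione enolate is the thermodynamic sink. The sequence comes back to the route at 5.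

Step 8. What may go wrong: self-alkylation of the Mannich base through the one free nucleophilic position of ring B (oligomerisation), and scrambling of the methylene bridge by retro-Michael reaction at elevated temperature. Fallback: the classical three-component methylene bridging. Setting out from 7, Friedel–Crafts butanoylation (butanoyl chloride, AlCl3, PhNO2; separation from the symmetric 2,6-dihydroxy-4-methoxy isomer) should give desaspidinol, 1-(2,4-dihydroxy-6-methoxyphenyl)butan-1-one F2. F2 and 6 are then condensed with aqueous formaldehyde in dilute aqueous KOH at 0 to 20 °C. The expected course is hydroxymethylation of the enolate of 6, dehydration to the methylene trione, and Michael addition of the phenoxide of F2 at the carbon between its two hydroxyls. After chromatographic removal of the symmetric dimers this comes back to the route at 16.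

Step 6. What may go wrong: metalation at a wrong site (the benzylic C–H next to nitrogen or a MOM methylene) or incomplete addition of the hindered aryllithium to the amide. Fallback: electrophilic aromatic substitution on the free phenol instead of metalation. Setting out from 10, MOM cleavage (HCl, MeOH) should give 2-[(dimethylamino)methyl]-5-methoxybenzene-1,3-diol hydrochloride F3, whose two free ring positions are equivalent by symmetry. Friedel–Crafts butanoylation (butanoyl chloride, AlCl3, PhNO2, 20 to 60 °C) then installs the ketone; a Fries rearrangement of any O-butanoate converges on the same product. This comes back to the route at 14.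

Further compounds
F1 | step 2 | methyl 4,4-dimethyl-3,5-dioxohexanoate | COC(=O)CC(=O)C(C)(C)C(C)=O
F2 | step 8 | 1-(2,4-dihydroxy-6-methoxyphenyl)butan-1-one (desaspidinol) | CCCC(=O)c1c(O)cc(O)cc1OC
F3 | step 6 | 2-[(dimethylamino)methyl]-5-methoxybenzene-1,3-diol hydrochloride | C[NH+](C)Cc1c(O)cc(OC)cc1O.[Cl-]
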